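Ring A is built last, by a Diels–Alder benzannulation on a chiral dihydropyranone. The step exploits the four adjacent substituted carbons of ring A (C4a carbonyl, C8a–O1, C8 prenyl, C7 hydroxyl): a prenyl-bearing 2-silyloxytriene adds across the sulfinyl-activated C=C bond of ring C, forming C4a–C5 and C8–C8a, and loss of sulfenic acid plus DDQ dehydrogenation aromatise the new ring in the same operation. The precursor, an (S)-2-chromenyl-5-(p-tolylsulfinyl)-2,3-dihydro-4H-pyran-4-one, already holds C2 and rings B and C; its sulfoxide arrives as a carbon nucleophile, so the chromene never meets an electrophile or a peracid, and both phenols are silyl ethers removed by one buffered fluoride step.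

Key step: step 11

Assumption: the titanium–(S)-BINOL catalyst of step 6 is taken to deliver the nucleophile to the Si face of aldehyde 7, as this catalyst class does with simple aryl aldehydes; the sense is checked by MTPA ester analysis of 11, and (R)-BINOL is used instead if it proves opposite.

Remark: the configuration at sulfur has no bearing on the final product; the enantiopure sulfoxide 12 is used so that any C2 epimer of 14 or 16 is a separable diastereomer. The sulfur descriptor changes from R (12, 14) to S (15, 16, 22) without any change in geometry, because the carbon attached to sulfur then outranks the tolyl group.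

Step 1
Reactants: 1 resorcinol; 2 3-methylbut-2-enoic acid
Product: 3 7-hydroxy-2,2-dimethylchroman-4-one
Conditions: P2O5, MeSO3H, 70 °C
Reagents that add atoms: none
Why: Friedel–Crafts acylation of resorcinol para to one hydroxyl followed by intramolecular oxa-Michael addition of the ortho hydroxyl is the standard one-pot entry to 2,2-dimethylchroman-4-ones and leaves the free hydroxyl at C7.

Step 2
Reactants: 3 7-hydroxy-2,2-dimethylchroman-4-one
Product: 5 2,2-dimethyl-2H-chromen-7-ol, via 2,2-dimethylchromane-4,7-diol 4 (not isolated)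
Conditions: LiAlH4, THF, 0 °C to reflux; 2 M aq. HCl, 0 to 20 °C
Reagents that add atoms: none
Why: Hydride reduction of the aryl ketone gives the racemic benzylic alcohol, and acid-catalysed E1 dehydration through the cation stabilised by the para oxygen removes that centre again and gives the conjugated chromene.

Step 3
Reactants: 5 2,2-dimethyl-2H-chromen-7-ol
Product: 6 7-hydroxy-2,2-dimethyl-2H-chromene-6-carbaldehyde
Conditions: (CH2O)n, MgCl2, Et3N, MeCN, reflux
Reagents that add atoms: paraformaldehyde (as formaldehyde), C=O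
Why: Magnesium-phenoxide-directed ortho-formylation (Casnati–Skattebøl reaction) should occur at C6, the ortho position that is para to the ring oxygen and not wedged between two oxygens, under non-acidic conditions that spare the chromene double bond.

Step 4
Reactants: 6 7-hydroxy-2,2-dimethyl-2H-chromene-6-carbaldehyde
Product: 7 2,2-dimethyl-7-(triisopropylsilyloxy)-2H-chromene-6-carbaldehyde
Conditions: iPr3SiCl, imidazole, DMF, 20 °C
Reagents that add atoms: chlorotriisopropylsilane, CC(C)[Si](Cl)(C(C)C)C(C)C
Why: Silylation of the hydrogen-bonded phenol by the chlorosilane under imidazole catalysis gives an aryl silyl ether bulky enough not to migrate to the benzylic alkoxide of step 7 and removable by fluoride together with the silyl group that arrives in step 11.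

Step 5
Reactants: 8 S-tert-butyl ethanethioate
Product: 9 1-(tert-butylthio)-1-(trimethylsilyloxy)ethene
Conditions: LiN(iPr)2, THF, −78 °C; Me3SiCl, −78 to 20 °C
Reagents that add atoms: chlorotrimethylsilane, C[Si](C)(C)Cl
Why: Deprotonation of the thioester by the lithium amide and O-silylation of the enolate is the standard route to the silyl ketene thioacetal needed as Mukaiyama aldol donor.

Step 6
Reactants: 7 2,2-dimethyl-7-(triisopropylsilyloxy)-2H-chromene-6-carbaldehyde; 9 1-(tert-butylthio)-1-(trimethylsilyloxy)ethene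
Product: 11 S-tert-butyl (3S)-3-[2,2-dimethyl-7-(triisopropylsilyloxy)-2H-chromen-6-yl]-3-hydroxypropanethioate, via trimethylsilyl ether of the aldol adduct 10 (not isolated)
Conditions: (S)-BINOL (20 mol %), Ti(OiPr)4 (20 mol %), 4 Å MS, Et2O, −20 °C; 10% aq. citric acid, THF, 0 °C
Reagents that add atoms: none
Why: Catalytic enantioselective Mukaiyama aldol addition: the BINOL-bound tetravalent titanium centre activates the aldehyde and blocks its Re face, so that C–C bond formation on the Si face sets the carbinol carbon as S, and brief mild acid cleaves only the trimethylsilyl ether.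

Step 7
Reactants: 11 S-tert-butyl (3S)-3-[2,2-dimethyl-7-(triisopropylsilyloxy)-2H-chromen-6-yl]-3-hydroxypropanethioate; 12 (R)-methyl p-tolyl sulfoxide
Product: 14 (4S)-4-[2,2-dimethyl-7-(triisopropylsilyloxy)-2H-chromen-6-yl]-4-hydroxy-1-[(R)-4-methylbenzenesulfinyl]butan-2-one, via (R)-(p-tolylsulfinyl)methyllithium 13 (not isolated)
Conditions: 12 (3.3 equiv), LiN(iPr)2 (3.3 equiv), THF, −78 °C; 11, −78 to −40 °C; aq. NH4Cl
Reagents that add atoms: none
Why: Claisen-type acylation of the alpha-sulfinyl carbanion by the thioester gives the beta-keto sulfoxide, the excess carbanion covering the hydroxyl proton and the acidic product, while the carbinol centre is untouched and sulfur keeps its configuration.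

Step 8
Reactants: 14 (4S)-4-[2,2-dimethyl-7-(triisopropylsilyloxy)-2H-chromen-6-yl]-4-hydroxy-1-[(R)-4-methylbenzenesulfinyl]butan-2-one
Product: 16 (2S)-2-[2,2-dimethyl-7-(triisopropylsilyloxy)-2H-chromen-6-yl]-5-[(S)-4-methylbenzenesulfinyl]-2,3-dihydro-4H-pyran-4-one, via sulfinyl enaminone 15 (not isolated)
Conditions: Me2NCH(OMe)2 (1.3 equiv), toluene, 20 to 40 °C
Reagents that add atoms: N,N-dimethylformamide dimethyl acetal, COC(OC)N(C)C
Why: Condensation of the methylene group flanked by C=O and S=O with the amide acetal gives an enaminone, and addition–elimination by the delta-hydroxyl (oxa-Michael addition, loss of dimethylamine) closes ring C through oxygen, so that the configuration at C2 is retained.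

Step 9
Reactants: 17 6-methylhept-5-en-2-one
Product: 20 7-methylocta-1,6-dien-3-one, via Mannich base 18 (not isolated), via quaternary ammonium iodide 19 (not isolated)
Conditions: LiN(iPr)2, THF, −78 °C; Me2N=CH2 I, −78 to 20 °C; MeI, Et2O, 20 °C; aq. NaHCO3, CH2Cl2, 20 °C
Reagents that add atoms: dimethylmethyleneammonium iodide, C=[N+](C)C.[I-]
Why: Mannich reaction of the kinetic, methyl-side lithium enolate with the iminium salt, N-methylation and E1cB elimination of trimethylamine make up the standard alpha-methylenation of a methyl ketone to a vinyl ketone.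

Step 10
Reactants: 20 7-methylocta-1,6-dien-3-one
Product: 21 (3Z)-3-(tert-butyldimethylsilyloxy)-7-methylocta-1,3,6-triene
Conditions: tBuMe2SiOTf, Et3N, Et2O, 0 °C
Reagents that add atoms: tert-butyldimethylsilyl trifluoromethanesulfonate, CC(C)(C)[Si](C)(C)OS(=O)(=O)C(F)(F)F
Why: Soft enolisation with the silyl triflate and amine can only take place toward C4, and the Z silyl enol ether, which keeps the chain trans to the vinyl group and so allows the s-cis diene conformation, should predominate.

Step 11
Reactants: 16 (2S)-2-[2,2-dimethyl-7-(triisopropylsilyloxy)-2H-chromen-6-yl]-5-[(S)-4-methylbenzenesulfinyl]-2,3-dihydro-4H-pyran-4-one; 21 (3Z)-3-(tert-butyldimethylsilyloxy)-7-methylocta-1,3,6-triene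
Product: 24 (2S)-7-(tert-butyldimethylsilyloxy)-2-[2,2-dimethyl-7-(triisopropylsilyloxy)-2H-chromen-6-yl]-8-(3-methylbut-2-en-1-yl)-2,3-dihydro-4H-chromen-4-one, via cis-fused sulfinyl cycloadduct 22 (not isolated), via 5,8-dihydro intermediate 23 (not isolated)
Conditions: 21 (2 equiv), NaHCO3 (solid), toluene, 80 °C; excess 21 removed at 0.1 mbar; DDQ (1.1 equiv), toluene, 0 to 20 °C
Reagents that add atoms: none
Why: Proposed new method: the electron-rich diene 21 and the C5=C6 bond of 16, whose acceptor character is raised by the ketone and the sulfinyl group, should combine in a normal-demand, probably asynchronous [4+2] cycloaddition in which the prenyl-bearing enol ether carbon bonds to C6 (future C8a) and the CH2 terminus to C5 (future C4a), after which thermal syn-elimination of the sulfenic acid from beta-keto sulfoxide 22 and hydride abstraction by DDQ from the doubly allylic CH2 of cyclohexadiene 23 give the arene. The closest known reaction type is the Diels–Alder benzannulation of alpha-sulfinyl enones and 3-sulfinylchromones with 2-silyloxydienes followed by sulfenic acid loss and oxidation, and a 5-sulfinyl-2,3-dihydro-4H-pyran-4-one has not yet served as the dienophile. Ring A, the only ring formed, closes as a six-membered carbocycle by the suprafacial [4+2] addition itself, both sigma bonds arising in one event so that no other ring size competes, and is then aromatised. No stereocentre survives from this step, since C4a, C8 and C8a of 22 are transient, and the remote C2 is protected by the absence of base and of strong Lewis acid, either of which could open ring C or ionise the benzylic C2–O bond. The regioselectivity needed (C8 to C8a) should follow from the pairing of the most nucleophilic diene terminus, the enol ether carbon, with the carbon that is beta to both C=O and S=O, the silyloxy donor outweighing the alkyl terminus and so placing the C7 oxygen para to C4a and next to the prenyl-bearing C8. The chemoselectivity needed in the oxidation should follow from removing the excess diene first and using one equivalent of DDQ in the cold, where the cyclohexadiene reacts faster than the chromene, the prenyl group or the C2–H bond.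

Step 12
Reactants: 24 (2S)-7-(tert-butyldimethylsilyloxy)-2-[2,2-dimethyl-7-(triisopropylsilyloxy)-2H-chromen-6-yl]-8-(3-methylbut-2-en-1-yl)-2,3-dihydro-4H-chromen-4-one
Product: 25 (2S)-7-hydroxy-2-(7-hydroxy-2,2-dimethyl-2H-chromen-6-yl)-8-(3-methylbut-2-en-1-yl)-2,3-dihydro-4H-chromen-4-one
Conditions: Bu4NF (2.5 equiv), AcOH (2.5 equiv), THF, 0 to 20 °C
Reagents that add atoms: none
Why: Fluoride-induced cleavage of both aryl silyl ethers (Si–O to Si–F exchange) in an acetic acid buffer frees the two phenols without the base that would open ring C and scramble C2 and without the acid that would cyclise the prenyl phenol or the chromene.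

Compound list

1 | resorcinol | Oc1cccc(O)c1 | starting material
2 | 3-methylbut-2-enoic acid | CC(C)=CC(=O)O | starting material
3 | 7-hydroxy-2,2-dimethylchroman-4-one | CC1(C)CC(=O)c2ccc(O)cc2O1 | intermediate
4 | 2,2-dimethylchromane-4,7-diol (racemic, not isolated) | CC1(C)CC(O)c2ccc(O)cc2O1 | intermediate
5 | 2,2-dimethyl-2H-chromen-7-ol | CC1(C)C=Cc2ccc(O)cc2O1 | intermediate
6 | 7-hydroxy-2,2-dimethyl-2H-chromene-6-carbaldehyde | CC1(C)C=Cc2cc(C=O)c(O)cc2O1 | intermediate
7 | 2,2-dimethyl-7-(triisopropylsilyloxy)-2H-chromene-6-carbaldehyde | CC1(C)C=Cc2cc(C=O)c(O[Si](C(C)C)(C(C)C)C(C)C)cc2O1 | intermediate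
8 | S-tert-butyl ethanethioate | CC(=O)SC(C)(C)C | starting material
9 | 1-(tert-butylthio)-1-(trimethylsilyloxy)ethene | C=C(O[Si](C)(C)C)SC(C)(C)C | intermediate
10 | S-tert-butyl (3S)-3-[2,2-dimethyl-7-(triisopropylsilyloxy)-2H-chromen-6-yl]-3-(trimethylsilyloxy)propanethioate (not isolated) | CC(C)(C)SC(=O)C[C@@H](c1cc2c(cc1O[Si](C(C)C)(C(C)C)C(C)C)OC(C)(C)C=C2)O[Si](C)(C)C | intermediate
11 | S-tert-butyl (3S)-3-[2,2-dimethyl-7-(triisopropylsilyloxy)-2H-chromen-6-yl]-3-hydroxypropanethioate | CC(C)(C)SC(=O)C[C@@H](c1cc2c(cc1O[Si](C(C)C)(C(C)C)C(C)C)OC(C)(C)C=C2)O | intermediate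
12 | (R)-methyl p-tolyl sulfoxide | C[S@@](=O)c1ccc(C)cc1 | starting material
13 | (R)-(p-tolylsulfinyl)methyllithium (not isolated) | [Li]C[S@@](=O)c1ccc(C)cc1 | intermediate
14 | (4S)-4-[2,2-dimethyl-7-(triisopropylsilyloxy)-2H-chromen-6-yl]-4-hydroxy-1-[(R)-4-methylbenzenesulfinyl]butan-2-one | O=C(C[C@@H](c1cc2c(cc1O[Si](C(C)C)(C(C)C)C(C)C)OC(C)(C)C=C2)O)C[S@@](=O)c1ccc(C)cc1 | intermediate
15 | (5S)-1-(dimethylamino)-5-[2,2-dimethyl-7-(triisopropylsilyloxy)-2H-chromen-6-yl]-5-hydroxy-2-[(S)-4-methylbenzenesulfinyl]pent-1-en-3-one (alkene geometry not fixed, not isolated) | CN(C)C=C(C(=O)C[C@@H](c1cc2c(cc1O[Si](C(C)C)(C(C)C)C(C)C)OC(C)(C)C=C2)O)[S@@](=O)c1ccc(C)cc1 | intermediate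
16 | (2S)-2-[2,2-dimethyl-7-(triisopropylsilyloxy)-2H-chromen-6-yl]-5-[(S)-4-methylbenzenesulfinyl]-2,3-dihydro-4H-pyran-4-one | O=C1C[C@@H](c2cc3c(cc2O[Si](C(C)C)(C(C)C)C(C)C)OC(C)(C)C=C3)OC=C1[S@@](=O)c1ccc(C)cc1 | intermediate
17 | 6-methylhept-5-en-2-one | CC(=O)CCC=C(C)C | starting material
18 | 1-(dimethylamino)-7-methyloct-6-en-3-one (not isolated) | CN(C)CCC(=O)CCC=C(C)C | intermediate
19 | trimethyl(7-methyl-3-oxooct-6-en-1-yl)ammonium iodide (not isolated) | C[N+](C)(C)CCC(=O)CCC=C(C)C.[I-] | intermediate
20 | 7-methylocta-1,6-dien-3-one | C=CC(=O)CCC=C(C)C | intermediate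
21 | (3Z)-3-(tert-butyldimethylsilyloxy)-7-methylocta-1,3,6-triene | C=C/C(O[Si](C)(C)C(C)(C)C)=C/CC=C(C)C | intermediate
22 | (2S)-7-(tert-butyldimethylsilyloxy)-2-[2,2-dimethyl-7-(triisopropylsilyloxy)-2H-chromen-6-yl]-8-(3-methylbut-2-en-1-yl)-4a-[(S)-4-methylbenzenesulfinyl]-2,3,4a,5,8,8a-hexahydro-4H-chromen-4-one (cis ring fusion, mixture at C4a, C8 and C8a, not isolated) | O=C1C[C@@H](c2cc3c(cc2O[Si](C(C)C)(C(C)C)C(C)C)OC(C)(C)C=C3)OC2C(CC=C(C)C)C(O[Si](C)(C)C(C)(C)C)=CCC12[S@@](=O)c1ccc(C)cc1 | intermediate
23 | (2S)-7-(tert-butyldimethylsilyloxy)-2-[2,2-dimethyl-7-(triisopropylsilyloxy)-2H-chromen-6-yl]-8-(3-methylbut-2-en-1-yl)-2,3,5,8-tetrahydro-4H-chromen-4-one (mixture at C8, not isolated) | O=C1C[C@@H](c2cc3c(cc2O[Si](C(C)C)(C(C)C)C(C)C)OC(C)(C)C=C3)OC2=C1CC=C(O[Si](C)(C)C(C)(C)C)C2CC=C(C)C | intermediate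
24 | (2S)-7-(tert-butyldimethylsilyloxy)-2-[2,2-dimethyl-7-(triisopropylsilyloxy)-2H-chromen-6-yl]-8-(3-methylbut-2-en-1-yl)-2,3-dihydro-4H-chromen-4-one | CC(C)=CCc1c(O[Si](C)(C)C(C)(C)C)ccc2c1O[C@H](c1cc3c(cc1O[Si](C(C)C)(C(C)C)C(C)C)OC(C)(C)C=C3)CC2=O | intermediate
25 | (2S)-7-hydroxy-2-(7-hydroxy-2,2-dimethyl-2H-chromen-6-yl)-8-(3-methylbut-2-en-1-yl)-2,3-dihydro-4H-chromen-4-one | CC(C)=CCc1c(O)ccc2c1O[C@H](c1cc3c(cc1O)OC(C)(C)C=C3)CC2=O | target

Total step count: 12. Longest linear sequence: 9 steps (steps 1, 2, 3, 4, 6, 7, 8, 11, 12).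

Steps most likely to fail

Step 11. The cycloaddition may be too slow at a temperature the diene tolerates, or bond formation may start at the wrong diene terminus. The oxidant may also abstract hydride from the C2–H bond of the electron-rich benzylic ether, or attack the chromene, before the cyclohexadiene is consumed. Partial loss of the C7 silyl group in the oxidation is harmless, since step 12 removes it anyway. The fallback uses known chemistry and takes ring A from an arene instead of building it; it sets out from aldehyde 7 and rejoins the route at 24. 2,4-Dihydroxyacetophenone is C-prenylated at C3 (prenyl bromide, aq. KOH, regioisomers separated) to give 1-[2,4-dihydroxy-3-(3-methylbut-2-en-1-yl)phenyl]ethan-1-one F1. Its non-chelated 4-hydroxyl is silylated (tBuMe2SiCl, imidazole) to 1-[4-(tert-butyldimethylsilyloxy)-2-hydroxy-3-(3-methylbut-2-en-1-yl)phenyl]ethan-1-one F2. Pyrrolidine-mediated condensation of F2 with 7 in toluene (Kabbe condensation) should pass through the 2'-hydroxychalcone F3 and close it by oxa-Michael addition to the racemic protected flavanone F4. Preparative HPLC on a polysaccharide chiral phase then delivers 24 for step 12.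

Step 6. Facial selectivity or turnover may be poor with this electron-rich aldehyde carrying a bulky ortho silyloxy group. The fallback sets the carbinol centre by reduction instead of by C–C bond formation; it sets out from aldehyde 7 and rejoins at 14. Addition of the lithium enolate of ethyl acetate (−78 °C, cold quench) gives racemic ethyl 3-[2,2-dimethyl-7-(triisopropylsilyloxy)-2H-chromen-6-yl]-3-hydroxypropanoate F5. Oxidation with MnO2 in CH2Cl2 gives ethyl 3-[2,2-dimethyl-7-(triisopropylsilyloxy)-2H-chromen-6-yl]-3-oxopropanoate F6. Asymmetric transfer hydrogenation (RuCl[(S,S)-TsDPEN](p-cymene), HCO2H, Et3N) should give ethyl (3S)-3-[2,2-dimethyl-7-(triisopropylsilyloxy)-2H-chromen-6-yl]-3-hydroxypropanoate F7. F7 is acylated by 13 under the conditions of step 7 to give 14.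

Step 7. The lithium aldolate may undergo retro-aldol cleavage, the silyl group may migrate from the phenol oxygen to the benzylic alkoxide, or the acylation may stall at the hindered thioester. The fallback assembles the chain in the other direction; it sets out from aldehyde 7 and sulfoxide 12 and rejoins at 14. Sulfoxide 12 is acylated with ethyl acetate (LiN(iPr)2, THF) to (R)-1-(4-methylbenzenesulfinyl)propan-2-one F8. Its dianion (2 equiv LiN(iPr)2, THF, −78 °C) adds through the methyl terminus to 7 and is quenched cold. This gives 14 together with its carbinol epimer (4R)-4-[2,2-dimethyl-7-(triisopropylsilyloxy)-2H-chromen-6-yl]-4-hydroxy-1-[(R)-4-methylbenzenesulfinyl]butan-2-one F9. The two diastereomers are separated by chromatography or crystallisation, and 14 continues in step 8.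

Further compounds

F1 | step 11 | 1-[2,4-dihydroxy-3-(3-methylbut-2-en-1-yl)phenyl]ethan-1-one | CC(=O)c1ccc(O)c(CC=C(C)C)c1O
F2 | step 11 | 1-[4-(tert-butyldimethylsilyloxy)-2-hydroxy-3-(3-methylbut-2-en-1-yl)phenyl]ethan-1-one | CC(=O)c1ccc(O[Si](C)(C)C(C)(C)C)c(CC=C(C)C)c1O
F3 | step 11 | (E)-1-[4-(tert-butyldimethylsilyloxy)-2-hydroxy-3-(3-methylbut-2-en-1-yl)phenyl]-3-[2,2-dimethyl-7-(triisopropylsilyloxy)-2H-chromen-6-yl]prop-2-en-1-one | CC(C)=CCc1c(O[Si](C)(C)C(C)(C)C)ccc(C(=O)/C=C/c2cc3c(cc2O[Si](C(C)C)(C(C)C)C(C)C)OC(C)(C)C=C3)c1O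
F4 | step 11 | racemic protected flavanone (racemate of 24) | CC(C)=CCc1c(O[Si](C)(C)C(C)(C)C)ccc2c1OC(c1cc3c(cc1O[Si](C(C)C)(C(C)C)C(C)C)OC(C)(C)C=C3)CC2=O
F5 | step 6 | racemic ethyl 3-[2,2-dimethyl-7-(triisopropylsilyloxy)-2H-chromen-6-yl]-3-hydroxypropanoate | CCOC(=O)CC(O)c1cc2c(cc1O[Si](C(C)C)(C(C)C)C(C)C)OC(C)(C)C=C2
F6 | step 6 | ethyl 3-[2,2-dimethyl-7-(triisopropylsilyloxy)-2H-chromen-6-yl]-3-oxopropanoate | CCOC(=O)CC(=O)c1cc2c(cc1O[Si](C(C)C)(C(C)C)C(C)C)OC(C)(C)C=C2
F7 | step 6 | ethyl (3S)-3-[2,2-dimethyl-7-(triisopropylsilyloxy)-2H-chromen-6-yl]-3-hydroxypropanoate | CCOC(=O)C[C@@H](c1cc2c(cc1O[Si](C(C)C)(C(C)C)C(C)C)OC(C)(C)C=C2)O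
F8 | step 7 | (R)-1-(4-methylbenzenesulfinyl)propan-2-one | CC(=O)C[S@@](=O)c1ccc(C)cc1
F9 | step 7 | (4R)-4-[2,2-dimethyl-7-(triisopropylsilyloxy)-2H-chromen-6-yl]-4-hydroxy-1-[(R)-4-methylbenzenesulfinyl]butan-2-one | O=C(C[C@H](c1cc2c(cc1O[Si](C(C)C)(C(C)C)C(C)C)OC(C)(C)C=C2)O)C[S@@](=O)c1ccc(C)cc1
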